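**Remark on the chemistry:** alcohol 9 and ether 10 are written as the 3,4-trans epimers expected to predominate; C4 becomes planar in step 8, so any 3,4-cis epimer is carried along, and 4-(benzyloxy)benzaldehyde 4 and 3,5-bis(benzyloxy)phenol 11 are taken as purchased.

## Analysis of the target

The target is a 4→8-linked biflavanoid. The upper unit is a 5-deoxyflavan-3-ol (rings A, C, B; guibourtinidol type). Its C4 is bonded to C8' of a lower epiafzelechin unit (rings D, F, E; primed numbers).

There are five stereocentres in two groups. C2 (R), C3 (S) and C4 (S) are contiguous in ring C and all-trans. C2' (R) and C3' (R) in ring F are cis. Ring D separates the two groups, so their mutual relation must be set by making each group in the absolute sense.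

The free compound has seven hydroxyls, five of them phenolic, and is prone to oxidation. C2 and C2' are benzylic ethers para to oxygen, and the C4–C8' bond is doubly benzylic; acid can ionise all three. The free phenols are therefore released only in the last step, under neutral conditions.

The synthesis is hard for three reasons:
- the interflavan bond must go to C8' and not C6', with the 3,4-trans geometry;
- the 2',3'-cis arrangement of ring F is the less stable one;
- the lower unit is not a cheap building block and is best grown on the upper one.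

The strategy rests on the array C8a'–O1'–C2'(ring E)–C3'(O)–C4'–C4a'. This is an aryl 1-arylpropargyl ether of ring D whose internal alkyne carbon has been oxidised (C3') and whose terminal carbon (C4') has been joined to the ortho position C4a'.

## Retrosynthetic reasoning

**21 ⇐ 20.** The six benzyl C–O bonds are cut last. Hexabenzyl alcohol 20 hides every phenol and the upper C3 hydroxyl behind one kind of group that falls under neutral hydrogenolysis, so the air- and acid-sensitive polyphenol exists only at the end.

**20 ⇐ 19.** The C3'–H bond is cut to give flavan-3-one 19. The cis relation of C2' and C3' is the less stable one and is hard to reach by ring closure, but it is the expected result of delivering a bulky hydride to a ketone from the face away from the C2' aryl group. The forward step must reduce without enolising C2'.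

**19 ⇐ 17 (through 18).** The C4'–C4a' bond and the C3' carbonyl oxygen are removed together, giving aryl propargyl ether 17. This cut is chosen because it turns ring F into a three-carbon unit hung on the ring D oxygen with C2' already configured. C4a' is the only free position ortho to that oxygen, so the ring can close in one place only. The forward reaction must put oxygen on the internal alkyne carbon and let ring D capture the resulting carbene 18.

**17 ⇐ 12 + 16.** The O1'–C2' ether bond is cut to phenol 12 and propargylic alcohol 16. The phenol is the natural nucleophile, and a substitution with inversion transfers the configuration of 16 to C2'. The forward step must stay on the invertive pathway although the carbon is benzylic and propargylic.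

**16 ⇐ 15 ⇐ 4 + 13 (through 14).** The C2'–C3' bond is cut between aldehyde 4 and silylalkyne 13, used as its zinc derivative 14. This sets C2' by a catalytic enantioselective carbonyl addition on a two-step side branch. The silyl group is then removed from 15.

**12 ⇐ 10 + 11.** The interflavan bond C4–C8' is cut to the C4 cation derived from flavan 10 and phenol 11. The upper unit is electrophilic at C4 by nature, and ring D is nucleophilic ortho to its free hydroxyl. The forward reaction must add anti to the C3 benzyloxy group (3,4-trans) and at the carbon next to the hydroxyl, which later becomes C8'.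

**10 ⇐ 9 ⇐ 8.** Both benzyl ethers of 10 are disconnected to diol 9, and 9 to dihydroflavonol 8 by removing hydride from C4. Benzylation is placed after the reduction so that no base ever meets the epimerisable α-hydroxy ketone. The C4 benzyloxy group doubles as the leaving group.

**8 ⇐ 6 (through 7) ⇐ 5.** The O1–C2 bond is cut to epoxy ketone 6, the freed phenol 7 being the species that cyclises. The epoxide is traced to chalcone 5. C3 comes from the enantioselective epoxidation and C2 from the ring opening at the benzylic carbon.

**5 ⇐ 3 + 4; 3 ⇐ 2 ⇐ 1.** The enone double bond is cut by aldol logic into ketone 3 and aldehyde 4. Ketone 3 is acetophenone 1 after benzylation of the para hydroxyl (2) and masking of the chelated ortho hydroxyl.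

## Alternatives that were turned down

**Alternative 1: ring D built de novo.** The bonds C8'–C8a' and C4a'–C5' are cut. The flavan-4-one A1 (the target skeleton with a C4' carbonyl, five benzyl ethers and free C5' and C7' hydroxyls) goes back to two partners. A2 is a bis(silyloxy)diene that already carries the upper flavan on its terminal carbon. A3 is a dihydropyranone that is ring F with both stereocentres and a sulfinyl group on the future C4a'.
- Forward key step: the nucleophilic terminus of A2 adds to the enone β-carbon of A3 (C8a'), the ketene acetal carbon bonds to C4a', and loss of the sulfur and silyl substituents aromatises the new ring to A1.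
- For: the interflavan bond exists before ring D does, so no C8'/C6' question arises. On this point the alternative is stronger than the chosen route, whose step 8 relies on a steric bias.
- Against: the reacting diene terminus is a secondary carbon loaded with the flavan. A3 needs its own enantioselective synthesis with the cis pattern. In A1, C3' lies α to the C4' carbonyl in the less stable cis arrangement, and the aromatisation conditions invite epimerisation. The C4' oxygen must then be removed by reduction and benzylic deoxygenation next to acid-labile bonds.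
- Comparison: the route would be clearly longer. The chosen route buys ring D, adds the three carbons of ring F in two operations, and carries no superfluous oxygen.

**Alternative 2: ring C by conjugate addition.** Ring C is cut at C4–C4a and O1–C2. The 4H-chromene A4 is traced to an ortho-hydroxyarylboronic acid A5 (ring A) and an enone A6, in which the complete benzylated lower flavan-3-ol carries at C8' a propenoyl chain ending in ring B.
- Forward key step: a rhodium–chiral diene catalyst adds A5 to A6 and creates C4. The phenol then condenses with the ketone to give A4. Hydroboration of the C2=C3 enol ether anti to the C4 aryl group would later set C2 and C3.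
- For: C4 is set by the catalyst and not by the substrate, and the position of the enone fixes the interflavan regiochemistry. In control of C4 this is as strong as or stronger than the chosen route.
- Against: the whole lower unit must first be made and benzylated in a sequence of its own and then functionalised at C8', which moves the C8'/C6' problem instead of removing it. The β-carbon of A6 sits on a hindered, electron-rich 2,6-dioxygenated ring and is a poor acceptor. A5 is prone to protodeboronation, and the enol ether A4 is labile to acid.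
- Comparison: the chosen route grows the lower unit on phenol 12 in four steps and obtains C4 by the trans-selective cation capture that is typical of 2,3-trans flavans.

**Alternative 3: ring F by epoxide opening.** Ring F is cut at O1'–C2'. The cis alcohol A7 (benzyl ethers on the upper unit and ring D, a pivalate on the ring E oxygen, free C3' hydroxyl) is traced to phenol A8, which carries at C4a' a methylene group attached to a cis-epoxide bearing ring E.
- Forward key step: a sulfonic acid activates the epoxide and the ring D phenol opens it at the benzylic carbon with inversion (6-endo). The epoxide oxygen stays on C3'.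
- For: both ring F stereocentres come from one epoxidation, the cis relation follows stereospecifically, and no ketone is involved, so C2' cannot enolise. Here the alternative is cleaner than the chosen route.
- Against: A8 needs a (Z)-3-arylallyl unit attached to the crowded C4a' and an enantioselective epoxidation of a cis-disubstituted alkene in a molecule full of electron-rich rings. The cyclisation must be strictly invertive at a benzylic carbon; any cationic character leaks to the more stable 2',3'-trans isomer, and five-membered closure at C3' competes. The pivalate that tames ring E costs differentiated protection and an extra deprotection.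
- Comparison: the chosen route sets C2' by a simple alkynylation and the cis relation by a hydride reduction that is typical of flavan-3-ones, and is shorter.

Key step: step 12

## Route

Step 1
Reactants: 1 2,4-dihydroxyacetophenone
Product: 2 1-[4-(benzyloxy)-2-hydroxyphenyl]ethanone
Conditions: BnBr (1.05 equiv), K2CO3, acetone, reflux
Reagents that add atoms: benzyl bromide, BrCc1ccccc1
Why: Williamson etherification; the ortho hydroxyl is hydrogen-bonded to the acetyl carbonyl and much less nucleophilic, so the para hydroxyl should be benzylated selectively.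

Step 2
Reactants: 2 1-[4-(benzyloxy)-2-hydroxyphenyl]ethanone
Product: 3 1-[4-(benzyloxy)-2-(methoxymethoxy)phenyl]ethanone
Conditions: NaH (1.1 equiv), MOMCl, DMF, 0 °C to rt
Reagents that add atoms: chloromethyl methyl ether, COCCl
Why: O-alkylation of the fully deprotonated chelated phenol; the acetal survives the basic aldol and peroxide steps, keeps the phenol from cyclising onto the enone or epoxide too early, and is removed by acid.

Step 3
Reactants: 3 1-[4-(benzyloxy)-2-(methoxymethoxy)phenyl]ethanone; 4 4-(benzyloxy)benzaldehyde
Product: 5 (E)-1-[4-(benzyloxy)-2-(methoxymethoxy)phenyl]-3-[4-(benzyloxy)phenyl]prop-2-en-1-one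
Conditions: KOH, EtOH/THF, rt
Reagents that add atoms: none
Why: Claisen–Schmidt condensation; the aldehyde cannot enolise and dehydration of the aldol through the enolate gives the conjugated E-alkene.

Step 4
Reactants: 5 (E)-1-[4-(benzyloxy)-2-(methoxymethoxy)phenyl]-3-[4-(benzyloxy)phenyl]prop-2-en-1-one
Product: 6 [(2R,3S)-3-[4-(benzyloxy)phenyl]oxiran-2-yl][4-(benzyloxy)-2-(methoxymethoxy)phenyl]methanone
Conditions: poly-L-leucine, urea–H2O2, DBU, THF, rt
Reagents that add atoms: urea–hydrogen peroxide, NC(N)=O.OO
Why: Juliá–Colonna epoxidation (Weitz–Scheffer addition of hydroperoxide within the helical peptide); the amide N–H groups at the helix terminus bind the enone and the peroxide and should deliver oxygen to one face, the L-peptide giving the (αR,βS) trans epoxide as with chalcone itself; the α-carbon becomes C3 and fixes the absolute configuration of the upper unit; the crystalline epoxide can be enriched by recrystallisation.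

Step 5
Reactants: 6 [(2R,3S)-3-[4-(benzyloxy)phenyl]oxiran-2-yl][4-(benzyloxy)-2-(methoxymethoxy)phenyl]methanone
Product: 8 (2R,3R)-7-(benzyloxy)-2-[4-(benzyloxy)phenyl]-3-hydroxychroman-4-one, via free-phenol epoxy ketone 7 (not isolated)
Conditions: conc. HCl, MeOH/THF, 55 °C
Reagents that add atoms: none
Why: Acid cleaves the acetal, and the freed phenol of 7 opens the protonated epoxide at the benzylic carbon (6-endo) with inversion to give the 2,3-trans dihydroflavonol; C3 is the untouched epoxide α-carbon, and if the benzylic carbon reacts with cationic character the closure should still lead to the diequatorial trans ring, so C2 ends as R in either case.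

Step 6
Reactants: 8 (2R,3R)-7-(benzyloxy)-2-[4-(benzyloxy)phenyl]-3-hydroxychroman-4-one
Product: 9 (2R,3S,4R)-7-(benzyloxy)-2-[4-(benzyloxy)phenyl]chromane-3,4-diol
Conditions: NaBH4, MeOH/THF, 0 °C
Reagents that add atoms: none
Why: Borohydride reduction of the aryl ketone should give mainly the 3,4-trans diol, and the C4 configuration has no consequence because C4 is ionised in step 8; removing the ketone also removes the base sensitivity of C2 and C3.

Step 7
Reactants: 9 (2R,3S,4R)-7-(benzyloxy)-2-[4-(benzyloxy)phenyl]chromane-3,4-diol
Product: 10 (2R,3S,4R)-3,4,7-tris(benzyloxy)-2-[4-(benzyloxy)phenyl]chromane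
Conditions: NaH, BnBr, Bu4NI (cat.), DMF, 0 °C to rt
Reagents that add atoms: benzyl bromide, BrCc1ccccc1
Why: Double Williamson etherification on a substrate without an enolisable centre; the C3 ether is the protecting group for the end of the route and the C4 ether is the leaving group for the next step.

Step 8
Reactants: 10 (2R,3S,4R)-3,4,7-tris(benzyloxy)-2-[4-(benzyloxy)phenyl]chromane; 11 3,5-bis(benzyloxy)phenol
Product: 12 2-[(2R,3S,4S)-3,7-bis(benzyloxy)-2-[4-(benzyloxy)phenyl]chroman-4-yl]-3,5-bis(benzyloxy)phenol
Conditions: 11 (3 equiv), BF3·OEt2 (0.5 equiv), CH2Cl2, −40 to 0 °C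
Reagents that add atoms: none
Why: Friedel–Crafts alkylation through the C4 benzylic cation, stabilised by O1 and the para C7 benzyloxy group; the phenol should attack anti to the C3 benzyloxy group and set the 3,4-trans (4S) configuration, and should react through the carbon ortho to its hydroxyl, which is flanked by OH and OBn and is less hindered than the carbon between the two benzyloxy groups, in analogy to the C8 preference of benzylated flavan-3-ol nucleophiles; the excess of 11 suppresses double alkylation.

Step 9
Reactants: 4 4-(benzyloxy)benzaldehyde; 13 ethynyltrimethylsilane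
Product: 15 (1S)-1-[4-(benzyloxy)phenyl]-3-(trimethylsilyl)prop-2-yn-1-ol, via alkynylzinc reagent 14 (not isolated)
Conditions: 13, Et2Zn, Cy2NH (5 mol %), Et2O, rt; then (R)-BINOL (20 mol %), Ti(OiPr)4 (50 mol %); then 4, rt
Reagents that add atoms: none
Why: Catalytic enantioselective alkynylzinc addition to an aromatic aldehyde; the BINOL–Ti(OiPr)4 complex activates 4 and, by the sense known for dialkylzinc additions with this catalyst, the (R)-ligand should direct the alkynyl group of 14 to the Re face, which gives the (1S) silyl alkynol; the enantiomeric purity is checked at this stage before the material is carried on.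

Step 10
Reactants: 15 (1S)-1-[4-(benzyloxy)phenyl]-3-(trimethylsilyl)prop-2-yn-1-ol
Product: 16 (1R)-1-[4-(benzyloxy)phenyl]prop-2-yn-1-ol
Conditions: K2CO3 (cat.), MeOH, rt
Reagents that add atoms: none
Why: Methanolysis of the alkynyl C–Si bond; the carbinol carbon is not touched, and the descriptor changes from S to R only because ethynyl ranks below aryl once silicon is gone.

Step 11
Reactants: 12 2-[(2R,3S,4S)-3,7-bis(benzyloxy)-2-[4-(benzyloxy)phenyl]chroman-4-yl]-3,5-bis(benzyloxy)phenol; 16 (1R)-1-[4-(benzyloxy)phenyl]prop-2-yn-1-ol
Product: 17 (2R,3S,4S)-3,7-bis(benzyloxy)-2-[4-(benzyloxy)phenyl]-4-[2,4-bis(benzyloxy)-6-{[(1S)-1-[4-(benzyloxy)phenyl]prop-2-yn-1-yl]oxy}phenyl]chromane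
Conditions: PPh3, DIAD, toluene, −20 °C to rt
Reagents that add atoms: none
Why: Mitsunobu etherification; the phenol protonates the phosphine–azodicarboxylate betaine and the phenoxide displaces the alkoxyphosphonium group of 16 with inversion, so the (1R) alcohol gives the (1S) ether, the future C2'; the non-polar solvent and low temperature are chosen to hold the reaction on the invertive pathway.

Step 12
Reactants: 17 (2R,3S,4S)-3,7-bis(benzyloxy)-2-[4-(benzyloxy)phenyl]-4-[2,4-bis(benzyloxy)-6-{[(1S)-1-[4-(benzyloxy)phenyl]prop-2-yn-1-yl]oxy}phenyl]chromane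
Product: 19 (2R)-5,7-bis(benzyloxy)-2-[4-(benzyloxy)phenyl]-8-[(2R,3S,4S)-3,7-bis(benzyloxy)-2-[4-(benzyloxy)phenyl]chroman-4-yl]chroman-3-one, via alpha-oxo gold carbene 18 (not isolated)
Conditions: (2-biphenylyl)(t-Bu)2PAuNTf2 (5 mol %), 8-methylquinoline N-oxide (2 equiv), 1,2-dichloroethane, rt, slow addition of 17
Reagents that add atoms: 8-methylquinoline N-oxide, Cc1cccc2ccc[n+]([O-])c12
Why: Cationic univalent gold binds the terminal alkyne of 17, the N-oxide oxygen adds to the internal carbon (the future C3'), and N–O cleavage releases 8-methylquinoline and leaves carbene 18 with the carbene centre on the terminal carbon (the future C4'). Ring D, activated by three oxygens, attacks the carbene carbon through C4a', which is ortho to the ether oxygen and para to the C7' benzyloxy group; rearomatisation and protodeauration give ketone 19 and return the catalyst. The closest known reaction type is the gold-catalysed N-oxide oxidation of aryl propargyl ethers to chroman-3-ones. Ring F closes as a six-membered ring by intramolecular Friedel–Crafts-type capture of the carbene, formally 6-exo with respect to the gold–carbon double bond, and this forms C4'–C4a'. No stereocentre is created: C2' is the propargylic carbon, takes no part in bond making or breaking, and should keep its configuration as long as no acid or strong base is present, so no acid additive is used and 19 is reduced without storage. Oxygen goes to the substituted alkyne carbon because the alkyne is terminal, and arylation can occur only at C4a' because C8' carries the upper flavan and five-membered closure onto ring E would need attack meta to its only oxygen. The step also needs oxidation to outrun direct hydroarylation of the gold-bound alkyne, which the bulky biaryl phosphine, the excess of oxidant and the slow addition of 17 are meant to secure.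

Step 13
Reactants: 19 (2R)-5,7-bis(benzyloxy)-2-[4-(benzyloxy)phenyl]-8-[(2R,3S,4S)-3,7-bis(benzyloxy)-2-[4-(benzyloxy)phenyl]chroman-4-yl]chroman-3-one
Product: 20 (2R,3R)-5,7-bis(benzyloxy)-2-[4-(benzyloxy)phenyl]-8-[(2R,3S,4S)-3,7-bis(benzyloxy)-2-[4-(benzyloxy)phenyl]chroman-4-yl]chroman-3-ol
Conditions: LiBH(s-Bu)3, THF, −78 °C; then aq. NH4Cl
Reagents that add atoms: none
Why: Ketone reduction by a bulky trialkylborohydride; the C2' aryl group shields its own face of the C3' carbonyl, so hydride should arrive anti to it and leave the hydroxyl cis to the aryl group (3'R), the usual outcome with flavan-3-ones; the low temperature and low basicity of the reagent keep C2' from enolising.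

Step 14
Reactants: 20 (2R,3R)-5,7-bis(benzyloxy)-2-[4-(benzyloxy)phenyl]-8-[(2R,3S,4S)-3,7-bis(benzyloxy)-2-[4-(benzyloxy)phenyl]chroman-4-yl]chroman-3-ol
Product: 21 (2R,3R)-8-[(2R,3S,4S)-3,7-dihydroxy-2-(4-hydroxyphenyl)chroman-4-yl]-2-(4-hydroxyphenyl)chromane-3,5,7-triol
Conditions: H2 (1 atm), Pd(OH)2/C, THF/MeOH, rt
Reagents that add atoms: none
Why: Hydrogenolysis of five aryl benzyl ethers and one alkyl benzyl ether under neutral conditions; the cyclic benzylic ethers O1–C2 and O1'–C2' and the C4–C8' bond are cleaved far more slowly and should survive if the reaction is stopped on completion; no stereocentre is touched.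

## Compound list

1 | 2,4-dihydroxyacetophenone | CC(=O)c1ccc(O)cc1O | starting material
2 | 1-[4-(benzyloxy)-2-hydroxyphenyl]ethanone | CC(=O)c1ccc(OCc2ccccc2)cc1O | intermediate
3 | 1-[4-(benzyloxy)-2-(methoxymethoxy)phenyl]ethanone | CC(=O)c1ccc(OCc2ccccc2)cc1OCOC | intermediate
4 | 4-(benzyloxy)benzaldehyde | O=Cc1ccc(OCc2ccccc2)cc1 | starting material
5 | (E)-1-[4-(benzyloxy)-2-(methoxymethoxy)phenyl]-3-[4-(benzyloxy)phenyl]prop-2-en-1-one | COCOc1cc(OCc2ccccc2)ccc1C(=O)/C=C/c1ccc(OCc2ccccc2)cc1 | intermediate
6 | [(2R,3S)-3-[4-(benzyloxy)phenyl]oxiran-2-yl][4-(benzyloxy)-2-(methoxymethoxy)phenyl]methanone | COCOc1cc(OCc2ccccc2)ccc1C(=O)[C@@H]1O[C@H]1c1ccc(OCc2ccccc2)cc1 | intermediate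
7 | [(2R,3S)-3-[4-(benzyloxy)phenyl]oxiran-2-yl][4-(benzyloxy)-2-hydroxyphenyl]methanone | Oc1cc(OCc2ccccc2)ccc1C(=O)[C@@H]1O[C@H]1c1ccc(OCc2ccccc2)cc1 | intermediate (not isolated)
8 | (2R,3R)-7-(benzyloxy)-2-[4-(benzyloxy)phenyl]-3-hydroxychroman-4-one | C(c1ccccc1)Oc1ccc([C@H]2Oc3cc(OCc4ccccc4)ccc3C(=O)[C@@H]2O)cc1 | intermediate
9 | (2R,3S,4R)-7-(benzyloxy)-2-[4-(benzyloxy)phenyl]chromane-3,4-diol | C(c1ccccc1)Oc1ccc([C@H]2Oc3cc(OCc4ccccc4)ccc3[C@@H](O)[C@@H]2O)cc1 | intermediate
10 | (2R,3S,4R)-3,4,7-tris(benzyloxy)-2-[4-(benzyloxy)phenyl]chromane | C(c1ccccc1)Oc1ccc([C@H]2Oc3cc(OCc4ccccc4)ccc3[C@@H](OCc3ccccc3)[C@@H]2OCc2ccccc2)cc1 | intermediate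
11 | 3,5-bis(benzyloxy)phenol | Oc1cc(OCc2ccccc2)cc(OCc2ccccc2)c1 | starting material
12 | 2-[(2R,3S,4S)-3,7-bis(benzyloxy)-2-[4-(benzyloxy)phenyl]chroman-4-yl]-3,5-bis(benzyloxy)phenol | C(c1ccccc1)Oc1ccc([C@H]2Oc3cc(OCc4ccccc4)ccc3[C@@H](c3c(OCc4ccccc4)cc(OCc4ccccc4)cc3O)[C@@H]2OCc2ccccc2)cc1 | intermediate
13 | ethynyltrimethylsilane | C#C[Si](C)(C)C | starting material
14 | ethyl[(trimethylsilyl)ethynyl]zinc | CC[Zn]C#C[Si](C)(C)C | intermediate (not isolated)
15 | (1S)-1-[4-(benzyloxy)phenyl]-3-(trimethylsilyl)prop-2-yn-1-ol | O[C@H](C#C[Si](C)(C)C)c1ccc(OCc2ccccc2)cc1 | intermediate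
16 | (1R)-1-[4-(benzyloxy)phenyl]prop-2-yn-1-ol | O[C@H](C#C)c1ccc(OCc2ccccc2)cc1 | intermediate
17 | (2R,3S,4S)-3,7-bis(benzyloxy)-2-[4-(benzyloxy)phenyl]-4-[2,4-bis(benzyloxy)-6-{[(1S)-1-[4-(benzyloxy)phenyl]prop-2-yn-1-yl]oxy}phenyl]chromane | C(c1ccccc1)Oc1ccc([C@H]2Oc3cc(OCc4ccccc4)ccc3[C@@H](c3c(OCc4ccccc4)cc(OCc4ccccc4)cc3O[C@@H](C#C)c3ccc(OCc4ccccc4)cc3)[C@@H]2OCc2ccccc2)cc1 | intermediate
18 | alpha-oxo gold carbene of 17: [(2-biphenylyl)(t-Bu)2P]Au=CH–C(=O)– unit on the (R)-configured ether carbon, triflimide salt | C(c1ccccc1)Oc1ccc([C@H]2Oc3cc(OCc4ccccc4)ccc3[C@@H](c3c(OCc4ccccc4)cc(OCc4ccccc4)cc3O[C@@H](C(=O)C=[Au][P+](C(C)(C)C)(C(C)(C)C)c3ccccc3-c3ccccc3)c3ccc(OCc4ccccc4)cc3)[C@@H]2OCc2ccccc2)cc1.[N-](S(=O)(=O)C(F)(F)F)S(=O)(=O)C(F)(F)F | intermediate (not isolated)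
19 | (2R)-5,7-bis(benzyloxy)-2-[4-(benzyloxy)phenyl]-8-[(2R,3S,4S)-3,7-bis(benzyloxy)-2-[4-(benzyloxy)phenyl]chroman-4-yl]chroman-3-one | C(c1ccccc1)Oc1ccc([C@H]2Oc3cc(OCc4ccccc4)ccc3[C@@H](c3c(OCc4ccccc4)cc(OCc4ccccc4)c4c3O[C@H](c3ccc(OCc5ccccc5)cc3)C(=O)C4)[C@@H]2OCc2ccccc2)cc1 | intermediate
20 | (2R,3R)-5,7-bis(benzyloxy)-2-[4-(benzyloxy)phenyl]-8-[(2R,3S,4S)-3,7-bis(benzyloxy)-2-[4-(benzyloxy)phenyl]chroman-4-yl]chroman-3-ol | C(c1ccccc1)Oc1ccc([C@H]2Oc3cc(OCc4ccccc4)ccc3[C@@H](c3c(OCc4ccccc4)cc(OCc4ccccc4)c4c3O[C@H](c3ccc(OCc5ccccc5)cc3)[C@H](O)C4)[C@@H]2OCc2ccccc2)cc1 | intermediate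
21 | (2R,3R)-8-[(2R,3S,4S)-3,7-dihydroxy-2-(4-hydroxyphenyl)chroman-4-yl]-2-(4-hydroxyphenyl)chromane-3,5,7-triol | Oc1ccc([C@H]2Oc3cc(O)ccc3[C@@H](c3c(O)cc(O)c4c3O[C@H](c3ccc(O)cc3)[C@H](O)C4)[C@@H]2O)cc1 | target

## Step count and least certain steps

Total: 14 steps. Longest linear sequence: 12 steps (steps 1–8 and 11–14 from compound 1). The propargylic alcohol branch (steps 9 and 10) joins at step 11.

**Step 12 (key step).** Several processes can divert the reaction:
- Ring D is very electron-rich and may attack the gold-bound alkyne directly, before the oxygen transfer, which is plain hydroarylation.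
- The doubly activated propargylic C–O bond may ionise under the Lewis-acidic metal, with loss of the C2' configuration or return to the phenol.
- The carbene may be oxidised a second time by the N-oxide.
- C2' of the product may epimerise by enolisation on standing.

Fallback, from 17 back to 19, reaching the ketone by way of the alkene. Treatment of 17 with Ph3PAuNTf2 in CH2Cl2 without oxidant should give by 6-endo hydroarylation the (2S)-5,7-bis(benzyloxy)-2-[4-(benzyloxy)phenyl]-8-[(2R,3S,4S)-3,7-bis(benzyloxy)-2-[4-(benzyloxy)phenyl]chroman-4-yl]-2H-chromene F1, with the propargylic centre untouched. Hydroboration with BH3·SMe2 and oxidation with NaOH/H2O2 should place boron on C3' anti to the C2' aryl group and give the 2',3'-trans alcohol (2R,3S)-5,7-bis(benzyloxy)-2-[4-(benzyloxy)phenyl]-8-[(2R,3S,4S)-3,7-bis(benzyloxy)-2-[4-(benzyloxy)phenyl]chroman-4-yl]chroman-3-ol F2. Oxidation of F2 with Dess–Martin periodinane in CH2Cl2 buffered with NaHCO3 returns to ketone 19, which enters step 13.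

**Step 11.** The alkoxyphosphonium intermediate carries a leaving group on a carbon that is both para-alkoxybenzylic and propargylic. Partial ionisation would erode the configuration at the future C2' and give the epimer of 17. The phenol is also hindered by the neighbouring flavan, so the substitution may be slow and elimination or alkylation of the hydrazide may take over.

Fallback, from 16 and 12 to 17, accepting the planar intermediate and controlling it with a ligand. Alcohol 16 (or its racemate) is converted with Boc2O and DMAP into tert-butyl (1R)-1-[4-(benzyloxy)phenyl]prop-2-yn-1-yl carbonate F3. Copper-catalysed enantioselective propargylic etherification of F3 with phenol 12 ([Cu(MeCN)4]BF4, a 2,6-bis(4-phenyloxazolinyl)pyridine ligand, i-Pr2NEt, toluene, −10 °C) proceeds through a copper allenylidene. The ligand enantiomer is chosen on a model phenol so that the (S)-ether forms, and the product is 17.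

**Step 8.** Alkylation may occur at the carbon para to the phenol hydroxyl, between the two benzyloxy groups, which would lead into the 4→6 series. O-alkylation of the phenol, double alkylation of ring D and some 3,4-cis addition are further possibilities.

Fallback, from 11 and 10 to 12, blocking the unwanted position. Bromination of 11 with NBS in CH2Cl2 at −78 °C should take place mainly para to the hydroxyl and give 3,5-bis(benzyloxy)-4-bromophenol F4, which is purified from any ortho isomer. Coupling of F4 with 10 under the conditions of step 8 can then occur only ortho to the hydroxyl and gives 2-[(2R,3S,4S)-3,7-bis(benzyloxy)-2-[4-(benzyloxy)phenyl]chroman-4-yl]-3,5-bis(benzyloxy)-4-bromophenol F5. Homogeneous hydrodebromination (Pd(OAc)2, PPh3, HCO2Na, DMF, 80 °C), which leaves benzyl ethers alone, returns to 12.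

**Step 5.** Methanol may open the epoxide at the benzylic carbon faster than the acetal is lost. A 1,2-aroyl shift or five-membered closure at the α-carbon may compete. A free benzylic cation may lower the trans selectivity.

## Further compounds

F1 | step 12 | (2S)-5,7-bis(benzyloxy)-2-[4-(benzyloxy)phenyl]-8-[(2R,3S,4S)-3,7-bis(benzyloxy)-2-[4-(benzyloxy)phenyl]chroman-4-yl]-2H-chromene | C(c1ccccc1)Oc1ccc([C@H]2Oc3cc(OCc4ccccc4)ccc3[C@@H](c3c(OCc4ccccc4)cc(OCc4ccccc4)c4c3O[C@H](c3ccc(OCc5ccccc5)cc3)C=C4)[C@@H]2OCc2ccccc2)cc1
F2 | step 12 | (2R,3S)-5,7-bis(benzyloxy)-2-[4-(benzyloxy)phenyl]-8-[(2R,3S,4S)-3,7-bis(benzyloxy)-2-[4-(benzyloxy)phenyl]chroman-4-yl]chroman-3-ol | C(c1ccccc1)Oc1ccc([C@H]2Oc3cc(OCc4ccccc4)ccc3[C@@H](c3c(OCc4ccccc4)cc(OCc4ccccc4)c4c3O[C@H](c3ccc(OCc5ccccc5)cc3)[C@@H](O)C4)[C@@H]2OCc2ccccc2)cc1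
F3 | step 11 | tert-butyl (1R)-1-[4-(benzyloxy)phenyl]prop-2-yn-1-yl carbonate | CC(C)(C)OC(=O)O[C@H](C#C)c1ccc(OCc2ccccc2)cc1
F4 | step 8 | 3,5-bis(benzyloxy)-4-bromophenol | Oc1cc(OCc2ccccc2)c(Br)c(OCc2ccccc2)c1
F5 | step 8 | 2-[(2R,3S,4S)-3,7-bis(benzyloxy)-2-[4-(benzyloxy)phenyl]chroman-4-yl]-3,5-bis(benzyloxy)-4-bromophenol | C(c1ccccc1)Oc1ccc([C@H]2Oc3cc(OCc4ccccc4)ccc3[C@@H](c3c(OCc4ccccc4)c(Br)c(OCc4ccccc4)cc3O)[C@@H]2OCc2ccccc2)cc1
A1 | alternative 1 | flavan-4-one form of the target skeleton: five benzyl ethers (upper 3, 7 and ring B, lower 3' and ring E), C4' carbonyl, free C5' and C7' hydroxyls, 2',3'-cis | C(c1ccccc1)Oc1ccc([C@H]2Oc3cc(OCc4ccccc4)ccc3[C@@H](c3c(O)cc(O)c4c3O[C@H](c3ccc(OCc5ccccc5)cc3)[C@H](OCc3ccccc3)C4=O)[C@@H]2OCc2ccccc2)cc1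
A2 | alternative 1 | benzylated upper flavan carrying at C4 a 4-methoxy-2,4-bis(trimethylsilyloxy)buta-1,3-dien-1-yl group (double-bond geometry left open, it is lost on aromatisation) | C(c1ccccc1)Oc1ccc([C@H]2Oc3cc(OCc4ccccc4)ccc3[C@@H](C=C(O[Si](C)(C)C)C=C(OC)O[Si](C)(C)C)[C@@H]2OCc2ccccc2)cc1
A3 | alternative 1 | 2,3-cis-3-(benzyloxy)-2-[4-(benzyloxy)phenyl]-5-(phenylsulfinyl)-2,3-dihydro-4H-pyran-4-one (configuration at sulfur left open) | O=C1C(S(=O)c2ccccc2)=CO[C@H](c2ccc(OCc3ccccc3)cc2)[C@@H]1OCc1ccccc1
A4 | alternative 2 | 7-(benzyloxy)-2-[4-(benzyloxy)phenyl]-4H-chromene carrying at C4 the benzylated lower flavan-3-ol through its C8' | C(c1ccccc1)Oc1ccc(C2=C[C@H](c3c(OCc4ccccc4)cc(OCc4ccccc4)c4c3O[C@H](c3ccc(OCc5ccccc5)cc3)[C@H](OCc3ccccc3)C4)c3ccc(OCc4ccccc4)cc3O2)cc1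
A5 | alternative 2 | [4-(benzyloxy)-2-hydroxyphenyl]boronic acid | OB(O)c1ccc(OCc2ccccc2)cc1O
A6 | alternative 2 | (E)-1-[4-(benzyloxy)phenyl]-3-[(2R,3R)-3,5,7-tris(benzyloxy)-2-[4-(benzyloxy)phenyl]chroman-8-yl]prop-2-en-1-one | O=C(/C=C/c1c(OCc2ccccc2)cc(OCc2ccccc2)c2c1O[C@H](c1ccc(OCc3ccccc3)cc1)[C@H](OCc1ccccc1)C2)c1ccc(OCc2ccccc2)cc1
A7 | alternative 3 | 2',3'-cis flavan-3'-ol of the target skeleton: benzyl ethers on the upper unit and ring D, pivalate on the ring E oxygen, free C3' hydroxyl | C(c1ccccc1)Oc1ccc([C@H]2Oc3cc(OCc4ccccc4)ccc3[C@@H](c3c(OCc4ccccc4)cc(OCc4ccccc4)c4c3O[C@H](c3ccc(OC(=O)C(C)(C)C)cc3)[C@H](O)C4)[C@@H]2OCc2ccccc2)cc1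
A8 | alternative 3 | ring D phenol with the benzylated upper flavan at C8' and a [(2R,3S)-3-[4-(pivaloyloxy)phenyl]oxiran-2-yl]methyl group at C4a' (cis-epoxide) | C(c1ccccc1)Oc1ccc([C@H]2Oc3cc(OCc4ccccc4)ccc3[C@@H](c3c(OCc4ccccc4)cc(OCc4ccccc4)c(C[C@H]4O[C@H]4c4ccc(OC(=O)C(C)(C)C)cc4)c3O)[C@@H]2OCc2ccccc2)cc1
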